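Ring A is built, not geranylated. C8, which carries the geranyl chain, lies between the oxygenated carbons C7 and C8a, the carbon–oxygen arrangement of an acetoacetate alkylated at its central carbon. C6–C7–C8–C8a is therefore taken from methyl 2-geranylacetoacetate as a 1-methoxy-1,3-bis(silyloxy)butadiene. Its Diels–Alder reaction with an enantiopure terminal ynone that already holds C5, C4a, C4, C3, the oxygenated C2 and ring B forms C6–C5 and C8a–C4a at once. Loss of methanol and of the labile silyl group then leaves the fully substituted ring A with the acyl chain next to a free phenol. Mitsunobu closure of ring C with inversion at C2 and desilylation finish the synthesis.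

Key step: step 9

Remark: the enol ether geometry of 4 and the ketene acetal geometry of 5 are drawn as single isomers for definiteness; either isomer or a mixture is expected to serve, because both double bonds are consumed on the way to the aromatic ring, and 12 is likewise a mixture at its ketal carbon.

Step 1
Reactants: 1 methyl acetoacetate; 2 geranyl bromide [(2E)-1-bromo-3,7-dimethylocta-2,6-diene]
Product: 3 methyl (4E)-2-acetyl-5,9-dimethyldeca-4,8-dienoate (methyl 2-geranylacetoacetate; racemic)
Conditions: NaH, THF, 0 °C; then 2 (0.8 equiv), 0 °C → rt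
Reagents that add atoms: none
Why: Acetoacetic ester alkylation: the soft sodium enolate displaces the primary allylic bromide by direct SN2 attack at carbon with the E-alkene retained, and the excess of 1 suppresses dialkylation.

Step 2
Reactants: 3 methyl 2-geranylacetoacetate
Product: 4 methyl (2E)-3-(tert-butyldimethylsilyloxy)-2-[(2E)-3,7-dimethylocta-2,6-dien-1-yl]but-2-enoate
Conditions: TBSOTf, Et3N, CH2Cl2, 0 °C
Reagents that add atoms: tert-butyldimethylsilyl trifluoromethanesulfonate, CC(C)(C)[Si](C)(C)OS(=O)(=O)C(F)(F)F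
Why: Silyl enol ether formation: the amine enolises the β-keto ester at the doubly activated carbon and the silyl triflate traps the ketone oxygen, which places the robust silyl group on the future C7 oxygen.

Step 3
Reactants: 4 silyl enol ether
Product: 5 (1E)-3-(tert-butyldimethylsilyloxy)-2-[(2E)-3,7-dimethylocta-2,6-dien-1-yl]-1-methoxy-1-(trimethylsilyloxy)buta-1,3-diene
Conditions: LiN(i-Pr)2, THF, −78 °C; TMSCl, −78 → 0 °C; non-aqueous work-up (pentane, filtration under Ar), used crude
Reagents that add atoms: chlorotrimethylsilane, C[Si](C)(C)Cl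
Why: Vinylogous (γ) deprotonation of the β-silyloxy enoate gives the ester dienolate, which is silylated on oxygen to the silyl ketene acetal, the standard preparation of 1-alkoxy-1,3-bis(silyloxy)butadienes.

Step 4
Reactants: 6 ethyl 3-(4-hydroxyphenyl)-3-oxopropanoate
Product: 7 ethyl 3-[4-(tert-butyldimethylsilyloxy)phenyl]-3-oxopropanoate
Conditions: TBSCl, imidazole, DMF, rt
Reagents that add atoms: tert-butyldimethylsilyl chloride, CC(C)(C)[Si](C)(C)Cl
Why: Imidazole-promoted O-silylation of the phenol, by far the most nucleophilic oxygen present; any enol silyl ether of the β-keto ester would be hydrolysed on work-up.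

Step 5
Reactants: 7 silylated β-keto ester
Product: 8 ethyl (3R)-3-[4-(tert-butyldimethylsilyloxy)phenyl]-3-hydroxypropanoate
Conditions: RuCl2[(S)-BINAP] (1 mol%), H2 (50 atm), EtOH, 50 °C
Reagents that add atoms: none
Why: Noyori asymmetric hydrogenation: the β-keto ester chelates divalent ruthenium through both carbonyl oxygens and the (S)-ligand directs hydride to the ketone face that gives the (R)-carbinol (the descriptor is opposite to that of the alkyl series because the aryl group outranks the CH2CO2Et arm).

Step 6
Reactants: 8 (R)-β-hydroxy ester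
Product: 9 (3R)-3-[4-(tert-butyldimethylsilyloxy)phenyl]-3-hydroxy-N-methoxy-N-methylpropanamide
Conditions: MeNHOMe·HCl, i-PrMgCl, THF, −20 → 0 °C
Reagents that add atoms: N,O-dimethylhydroxylamine hydrochloride, CNOC.Cl
Why: Weinreb amide formation by aminolysis of the ester with the chloromagnesium amide; the carbinol is carried as its magnesium alkoxide, a poor leaving group, so amidation before O-silylation avoids β-elimination and leaves the stereocentre untouched.

Step 7
Reactants: 9 β-hydroxy Weinreb amide
Product: 10 (3R)-3-[4-(tert-butyldimethylsilyloxy)phenyl]-N-methoxy-N-methyl-3-(triethylsilyloxy)propanamide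
Conditions: TESCl, imidazole, DMF, 0 °C
Reagents that add atoms: chlorotriethylsilane, CC[Si](Cl)(CC)CC
Why: Routine silylation of a secondary alcohol; the triethylsilyl ether is chosen because it is removable later by weak acid in the presence of the aryl tert-butyldimethylsilyl ethers.

Step 8
Reactants: 10 silylated Weinreb amide
Product: 11 (5R)-5-[4-(tert-butyldimethylsilyloxy)phenyl]-5-(triethylsilyloxy)pent-1-yn-3-one
Conditions: HC≡CMgBr, THF, 0 °C; inverse quench into cold aq. NaHSO4/Et2O
Reagents that add atoms: ethynylmagnesium bromide, C#C[Mg]Br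
Why: Weinreb ketone synthesis: the magnesium-chelated tetrahedral adduct stops at single addition, and the cold acidic inverse quench protonates the released N,O-dimethylhydroxylamine before it can add to the terminal ynone.

Step 9
Reactants: 5 bis(silyloxy)diene; 11 (R)-ynone
Product: 14 (3R)-1-[4-(tert-butyldimethylsilyloxy)-3-geranyl-2-hydroxyphenyl]-3-[4-(tert-butyldimethylsilyloxy)phenyl]-3-(triethylsilyloxy)propan-1-one, via cyclohexa-1,4-diene cycloadduct 12 (not isolated), via aryl trimethylsilyl ether 13 (not isolated)
Conditions: 5 (1.5 equiv), toluene, −40 °C → rt; then silica gel, wet EtOAc, rt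
Reagents that add atoms: none
Why: The electron-rich diene and the electron-poor ynone combine in a normal-electron-demand, concerted but asynchronous Diels–Alder reaction in which the unsubstituted diene terminus (largest HOMO coefficient, future C6) bonds ahead to the terminal alkyne carbon (largest LUMO coefficient, future C5) and the ketene acetal carbon (future C8a) bonds to the carbonyl-bearing alkyne carbon (future C4a). The closest known reaction type is the benzannulation of 1-alkoxy-1,3-bis(silyloxy)butadienes with acetylenic ketones and esters, which gives resorcinol derivatives. Ring A is closed in this one intermolecular [4+2] event to give 12, whose mixed methyl trimethylsilyl ketal expels methanol across C8a and C6 to aromatise to 13, and the aryl trimethylsilyl ether, the most labile silyl group present, is hydrolysed on silica to the phenol that hydrogen-bonds to the new ketone. No stereocentre is created (the ketal carbon of 12 is transient), and the remote (R)-carbinol is not involved under these neutral conditions. The selectivity needed is regiochemical, acyl group next to the free hydroxyl, and it is secured by the matched polarisation of the two partners; the geranyl group, fixed on the internal diene carbon, can only end up at C8 between the two oxygens, and the absence of acid protects its alkenes and the triethylsilyl ether.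

Step 10
Reactants: 14 benzannulation product
Product: 15 (3R)-1-[4-(tert-butyldimethylsilyloxy)-3-geranyl-2-hydroxyphenyl]-3-[4-(tert-butyldimethylsilyloxy)phenyl]-3-hydroxypropan-1-one
Conditions: AcOH/THF/H2O (3:1:1), 0 °C → rt
Reagents that add atoms: none
Why: Acid-catalysed silyl ether hydrolysis is fastest for the small alkyl triethylsilyl ether, whereas aryl tert-butyldimethylsilyl ethers are comparatively acid-stable, and acetic acid is too weak to ionise the benzylic carbinol or to cyclise the geranyl chain.

Step 11
Reactants: 15 phenolic β-hydroxy ketone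
Product: 16 (2S)-7-(tert-butyldimethylsilyloxy)-2-[4-(tert-butyldimethylsilyloxy)phenyl]-8-geranylchroman-4-one
Conditions: PPh3, DIAD (added slowly), toluene, 0 °C
Reagents that add atoms: none
Why: Intramolecular Mitsunobu etherification: the chelated C8a phenol is acidic enough to protonate the betaine, the benzylic alcohol becomes the alkoxyphosphonium ion, and the phenoxide displaces it in a 6-exo-tet SN2 closure of ring C with inversion, so (R) becomes (2S); the non-polar solvent and low temperature disfavour ionisation.

Step 12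
Reactants: 16 bis-silylated flavanone
Product: 17 (2S)-7,4'-dihydroxy-8-geranylflavanone
Conditions: Bu4NF/AcOH (1:1), THF, 0 °C
Reagents that add atoms: none
Why: Fluoride-mediated cleavage of the two aryl silyl ethers; buffering with acetic acid keeps the medium non-basic, so the flavanone cannot open to the chalcone by retro-oxa-Michael reaction and C2 keeps its configuration.

Compound list
1 | methyl acetoacetate | COC(=O)CC(C)=O | starting material
2 | geranyl bromide | CC(C)=CCC/C(C)=C/CBr | starting material
3 | methyl (4E)-2-acetyl-5,9-dimethyldeca-4,8-dienoate (racemic) | COC(=O)C(C/C=C(\C)CCC=C(C)C)C(C)=O | intermediate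
4 | methyl (2E)-3-(tert-butyldimethylsilyloxy)-2-[(2E)-3,7-dimethylocta-2,6-dien-1-yl]but-2-enoate | COC(=O)/C(C/C=C(\C)CCC=C(C)C)=C(\C)O[Si](C)(C)C(C)(C)C | intermediate
5 | (1E)-3-(tert-butyldimethylsilyloxy)-2-[(2E)-3,7-dimethylocta-2,6-dien-1-yl]-1-methoxy-1-(trimethylsilyloxy)buta-1,3-diene | CO/C(O[Si](C)(C)C)=C(/C/C=C(\C)CCC=C(C)C)C(=C)O[Si](C)(C)C(C)(C)C | intermediate
6 | ethyl 3-(4-hydroxyphenyl)-3-oxopropanoate | CCOC(=O)CC(=O)c1ccc(O)cc1 | starting material
7 | ethyl 3-[4-(tert-butyldimethylsilyloxy)phenyl]-3-oxopropanoate | CCOC(=O)CC(=O)c1ccc(O[Si](C)(C)C(C)(C)C)cc1 | intermediate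
8 | ethyl (3R)-3-[4-(tert-butyldimethylsilyloxy)phenyl]-3-hydroxypropanoate | CCOC(=O)C[C@@H](O)c1ccc(O[Si](C)(C)C(C)(C)C)cc1 | intermediate
9 | (3R)-3-[4-(tert-butyldimethylsilyloxy)phenyl]-3-hydroxy-N-methoxy-N-methylpropanamide | CON(C)C(=O)C[C@@H](O)c1ccc(O[Si](C)(C)C(C)(C)C)cc1 | intermediate
10 | (3R)-3-[4-(tert-butyldimethylsilyloxy)phenyl]-N-methoxy-N-methyl-3-(triethylsilyloxy)propanamide | CON(C)C(=O)C[C@@H](O[Si](CC)(CC)CC)c1ccc(O[Si](C)(C)C(C)(C)C)cc1 | intermediate
11 | (5R)-5-[4-(tert-butyldimethylsilyloxy)phenyl]-5-(triethylsilyloxy)pent-1-yn-3-one | C#CC(=O)C[C@@H](O[Si](CC)(CC)CC)c1ccc(O[Si](C)(C)C(C)(C)C)cc1 | intermediate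
12 | (3R)-1-[4-(tert-butyldimethylsilyloxy)-5-geranyl-6-methoxy-6-(trimethylsilyloxy)cyclohexa-1,4-dien-1-yl]-3-[4-(tert-butyldimethylsilyloxy)phenyl]-3-(triethylsilyloxy)propan-1-one (both configurations at the ketal carbon) | COC1(O[Si](C)(C)C)C(C/C=C(\C)CCC=C(C)C)=C(O[Si](C)(C)C(C)(C)C)CC=C1C(=O)C[C@@H](O[Si](CC)(CC)CC)c2ccc(O[Si](C)(C)C(C)(C)C)cc2 | intermediate
13 | (3R)-1-[4-(tert-butyldimethylsilyloxy)-3-geranyl-2-(trimethylsilyloxy)phenyl]-3-[4-(tert-butyldimethylsilyloxy)phenyl]-3-(triethylsilyloxy)propan-1-one | CC(C)=CCC/C(C)=C/Cc1c(O[Si](C)(C)C(C)(C)C)ccc(C(=O)C[C@@H](O[Si](CC)(CC)CC)c2ccc(O[Si](C)(C)C(C)(C)C)cc2)c1O[Si](C)(C)C | intermediate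
14 | (3R)-1-[4-(tert-butyldimethylsilyloxy)-3-geranyl-2-hydroxyphenyl]-3-[4-(tert-butyldimethylsilyloxy)phenyl]-3-(triethylsilyloxy)propan-1-one | CC(C)=CCC/C(C)=C/Cc1c(O[Si](C)(C)C(C)(C)C)ccc(C(=O)C[C@@H](O[Si](CC)(CC)CC)c2ccc(O[Si](C)(C)C(C)(C)C)cc2)c1O | intermediate
15 | (3R)-1-[4-(tert-butyldimethylsilyloxy)-3-geranyl-2-hydroxyphenyl]-3-[4-(tert-butyldimethylsilyloxy)phenyl]-3-hydroxypropan-1-one | CC(C)=CCC/C(C)=C/Cc1c(O[Si](C)(C)C(C)(C)C)ccc(C(=O)C[C@@H](O)c2ccc(O[Si](C)(C)C(C)(C)C)cc2)c1O | intermediate
16 | (2S)-7-(tert-butyldimethylsilyloxy)-2-[4-(tert-butyldimethylsilyloxy)phenyl]-8-geranylchroman-4-one | CC(C)=CCC/C(C)=C/Cc1c(O[Si](C)(C)C(C)(C)C)ccc2c1O[C@H](c1ccc(O[Si](C)(C)C(C)(C)C)cc1)CC2=O | intermediate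
17 | (2S)-7,4'-dihydroxy-8-geranylflavanone | CC(C)=CCC/C(C)=C/Cc1c(O)ccc2c1O[C@H](c1ccc(O)cc1)CC2=O | target

Total step count: 12 (3 for the diene, 5 for the ynone, the key step, 3 after it).
Longest linear sequence: 9 steps (6 to 17, steps 4 to 12).

Steps most likely to fail

Step 9. The nucleophilic ketene acetal may trigger loss of the β-triethylsilyloxy group from the ynone (enolisation toward the benzylic carbon, then elimination), or ring closure at the crowded ketene acetal terminus may lag so that open-chain conjugate adducts and diene hydrolysis take over. The fallback keeps the ring construction but moves the stereocentre out of the dienophile and sets it afterwards by catalysis. It sets out from 5 and returns at 15.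
- Diene 5 and commercial but-3-yn-2-one (CC(=O)C#C; toluene, −40 °C → rt, then silica) should give, through the cycloadduct 1-[4-(tert-butyldimethylsilyloxy)-5-geranyl-6-methoxy-6-(trimethylsilyloxy)cyclohexa-1,4-dien-1-yl]ethanone F1 and the aryl silyl ether 1-[4-(tert-butyldimethylsilyloxy)-3-geranyl-2-(trimethylsilyloxy)phenyl]ethanone F2, the acetophenone 1-[4-(tert-butyldimethylsilyloxy)-3-geranyl-2-hydroxyphenyl]ethanone F3.
- TMSOTf/Et3N (CH2Cl2, 0 °C) silylates both the phenol and the enol to give the enol silyl ether tert-butyl{2-geranyl-3-(trimethylsilyloxy)-4-[1-(trimethylsilyloxy)ethenyl]phenoxy}dimethylsilane F4.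
- A catalytic enantioselective Mukaiyama aldol addition of F4 to commercial 4-(tert-butyldimethylsilyloxy)benzaldehyde (O=Cc1ccc(O[Si](C)(C)C(C)(C)C)cc1) follows, with SiCl4, a chiral bisphosphoramide derived from 2,2'-diamino-1,1'-binaphthyl (5 mol%), i-Pr2NEt, CH2Cl2, −78 °C. The catalyst enantiomer is the one that directs the enol ether to the Re face of the aldehyde, which corresponds to the (R)-carbinol. Aqueous work-up also frees the chelated phenol and gives 15 directly.

Step 11. Deprotonation next to the ketone may expel the activated oxygen to give the chalcone, and ionisation of the electron-rich benzylic alkoxyphosphonium ion may let ring C close without inversion; both processes erode the enantiomeric purity at C2. The fallback sets C2 by catalyst-controlled conjugate arylation of a chromone instead of by substitution. It sets out from 5 and returns at 16.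
- Diene 5 is taken with but-3-yn-2-one to acetophenone F3 as described above.
- Me2NCH(OMe)2 (toluene, 90 °C) converts F3 into the enaminone (2E)-1-[4-(tert-butyldimethylsilyloxy)-3-geranyl-2-hydroxyphenyl]-3-(dimethylamino)prop-2-en-1-one F5.
- Warm acetic acid (60 °C) closes F5, with loss of dimethylamine, to the chromone 7-(tert-butyldimethylsilyloxy)-8-geranyl-4H-chromen-4-one F6.
- Hayashi–Miyaura 1,4-addition of commercial [4-(tert-butyldimethylsilyloxy)phenyl]boronic acid (OB(O)c1ccc(O[Si](C)(C)C(C)(C)C)cc1) to F6 follows, with [Rh(OH)(cod)]2 and an electron-poor atropisomeric bisphosphine of the MeO-BIPHEP type in toluene/H2O at rt. The ligand enantiomer is the one that delivers the aryl group to the Re face of C2, which should give 16. Premature loss of an aryl silyl group would be harmless, since step 12 removes both.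

Step 8. The released N,O-dimethylhydroxylamine or excess acetylide may add in conjugate fashion to the very electrophilic terminal ynone during the quench, and the acidic quench that prevents this may start to cleave the triethylsilyl ether. The fallback replaces acyl substitution by aldehyde addition and oxidation. It sets out from 10 and returns at 11.
- i-Bu2AlH (THF, −78 °C) reduces 10 to the aldehyde (3R)-3-[4-(tert-butyldimethylsilyloxy)phenyl]-3-(triethylsilyloxy)propanal F7.
- HC≡CMgBr (THF, −78 °C) adds to give the propargylic alcohol (5R)-5-[4-(tert-butyldimethylsilyloxy)phenyl]-5-(triethylsilyloxy)pent-1-yn-3-ol F8 as both epimers at the new carbinol.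
- Dess–Martin periodinane (NaHCO3, CH2Cl2, 0 °C) oxidises both epimers to 11 under neutral conditions with no amine present.

Further compounds
F1 | step 9 | 1-[4-(tert-butyldimethylsilyloxy)-5-geranyl-6-methoxy-6-(trimethylsilyloxy)cyclohexa-1,4-dien-1-yl]ethanone | CC(=O)C1=CCC(O[Si](C)(C)C(C)(C)C)=C(C/C=C(\C)CCC=C(C)C)C1(OC)O[Si](C)(C)C
F2 | step 9 | 1-[4-(tert-butyldimethylsilyloxy)-3-geranyl-2-(trimethylsilyloxy)phenyl]ethanone | CC(=O)c1ccc(O[Si](C)(C)C(C)(C)C)c(C/C=C(\C)CCC=C(C)C)c1O[Si](C)(C)C
F3 | step 9 | 1-[4-(tert-butyldimethylsilyloxy)-3-geranyl-2-hydroxyphenyl]ethanone | CC(=O)c1ccc(O[Si](C)(C)C(C)(C)C)c(C/C=C(\C)CCC=C(C)C)c1O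
F4 | step 9 | tert-butyl{2-geranyl-3-(trimethylsilyloxy)-4-[1-(trimethylsilyloxy)ethenyl]phenoxy}dimethylsilane | C=C(O[Si](C)(C)C)c1ccc(O[Si](C)(C)C(C)(C)C)c(C/C=C(\C)CCC=C(C)C)c1O[Si](C)(C)C
F5 | step 11 | (2E)-1-[4-(tert-butyldimethylsilyloxy)-3-geranyl-2-hydroxyphenyl]-3-(dimethylamino)prop-2-en-1-one | CN(C)/C=C/C(=O)c1ccc(O[Si](C)(C)C(C)(C)C)c(C/C=C(\C)CCC=C(C)C)c1O
F6 | step 11 | 7-(tert-butyldimethylsilyloxy)-8-geranyl-4H-chromen-4-one | O=c1ccoc2c(C/C=C(\C)CCC=C(C)C)c(O[Si](C)(C)C(C)(C)C)ccc12
F7 | step 8 | (3R)-3-[4-(tert-butyldimethylsilyloxy)phenyl]-3-(triethylsilyloxy)propanal | O=CC[C@@H](O[Si](CC)(CC)CC)c1ccc(O[Si](C)(C)C(C)(C)C)cc1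
F8 | step 8 | (5R)-5-[4-(tert-butyldimethylsilyloxy)phenyl]-5-(triethylsilyloxy)pent-1-yn-3-ol (both epimers at C3) | C#CC(O)C[C@@H](O[Si](CC)(CC)CC)c1ccc(O[Si](C)(C)C(C)(C)C)cc1
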